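The disconnection on which the route rests is the bond between C1 of ring A (the 2,4-dihydroxy-3,6-dimethylphenyl ring) and the carbonyl carbon of the central ester. Ring A then derives from mirror-symmetric 2,5-dimethylresorcinol, whose two free ring carbons are equivalent and each lies ortho to an oxygen. Its bis-MOM ether is ring-lithiated under oxygen direction and acylated by the imidazole-1-carboxylate of the ring B benzylic alcohol, which already carries the complete C(=O)O–CH2–aryl unit. One operation thus joins the two elaborated halves as the hindered ester; ring B comes from methyl atrarate by lateral oxygenation, and one acid treatment removes all five MOM groups.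

Key step: step 6

Remark: the target has no stereocentre and is achiral, so no stereocontrol is required; 2,5-dimethylresorcinol and methyl 2,4-dihydroxy-3,6-dimethylbenzoate (methyl atrarate) are taken as commercial.

Step 1
Reactants: 1 2,5-dimethylbenzene-1,3-diol (2,5-dimethylresorcinol)
Product: 2 1,3-bis(methoxymethoxy)-2,5-dimethylbenzene
Conditions: NaH (2.5 equiv), MOMCl (2.4 equiv), DMF, 0 °C → rt
Reagents that add atoms: chloromethyl methyl ether (MOMCl), COCCl
Why: Williamson-type O-alkylation of the bis-phenoxide with the reactive α-chloro ether should cap both phenols as MOM acetals, which later direct the ring lithiation.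

Step 2
Reactants: 3 methyl 2,4-dihydroxy-3,6-dimethylbenzoate (methyl atrarate)
Product: 4 methyl 2,4-bis(methoxymethoxy)-3,6-dimethylbenzoate
Conditions: NaH (2.6 equiv), MOMCl (2.5 equiv), DMF, 0 °C → rt
Reagents that add atoms: chloromethyl methyl ether (MOMCl), COCCl
Why: Williamson-type O-alkylation, in which full deprotonation by NaH breaks the hydrogen bond of the C2 hydroxyl to the ester so that both phenols should be capped before the anion chemistry of step 3.

Step 3
Reactants: 4 methyl 2,4-bis(methoxymethoxy)-3,6-dimethylbenzoate
Product: 7 5,7-bis(methoxymethoxy)-6-methyl-2-benzofuran-1(3H)-one (the bis-MOM phthalide), via benzylic lithium compound 5 (not isolated), via lithium alkoxide 6 (not isolated)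
Conditions: LDA (1.2 equiv), THF, −78 °C; 2-(phenylsulfonyl)-3-phenyloxaziridine (1.3 equiv), −78 °C → rt; aq. NH4Cl
Reagents that add atoms: 2-(phenylsulfonyl)-3-phenyloxaziridine, O=S(=O)(c1ccccc1)N1OC1c1ccccc1
Why: Lateral lithiation of an o-toluate followed by Davis-type electrophilic hydroxylation: only the C6 methyl is conjugated with the ester and gives a stabilised dienolate, the oxaziridine should transfer oxygen to the benzylic carbon, and the alkoxide should close on the neighbouring methyl ester (5-exo-trig lactonisation) with loss of methoxide.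

Step 4
Reactants: 7 5,7-bis(methoxymethoxy)-6-methyl-2-benzofuran-1(3H)-one
Product: 9 methoxymethyl 2-(hydroxymethyl)-4,6-bis(methoxymethoxy)-5-methylbenzoate, via potassium carboxylate 8 (not isolated)
Conditions: KOH (1.05 equiv), MeOH/H2O, 50 °C; evaporate, toluene azeotrope; MOMCl (1.05 equiv), DMF, 0 °C; cold neutral work-up, used at once
Reagents that add atoms: potassium hydroxide, [K+].[OH-]; chloromethyl methyl ether (MOMCl), COCCl
Why: Saponification of the lactone followed by chemoselective O-alkylation of the carboxylate, the only anionic nucleophile present, should give the acetal ester while the neutral benzylic hydroxyl stays free, and the two ortho substituents should slow relactonisation.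

Step 5
Reactants: 9 methoxymethyl 2-(hydroxymethyl)-4,6-bis(methoxymethoxy)-5-methylbenzoate
Product: 10 methoxymethyl 2-{[(1H-imidazole-1-carbonyl)oxy]methyl}-4,6-bis(methoxymethoxy)-5-methylbenzoate
Conditions: CDI (1.5 equiv), CH2Cl2, 0 °C → rt; cold water wash, short silica filtration
Reagents that add atoms: 1,1'-carbonyldiimidazole (CDI), O=C(n1ccnc1)n1ccnc1
Why: Acylation of the primary alcohol by CDI should give an isolable alkoxycarbonyl imidazole (an activated carbamate) and at the same time remove the free hydroxyl that could relactonise.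

Step 6
Reactants: 2 1,3-bis(methoxymethoxy)-2,5-dimethylbenzene; 10 methoxymethyl 2-{[(1H-imidazole-1-carbonyl)oxy]methyl}-4,6-bis(methoxymethoxy)-5-methylbenzoate
Product: 12 methoxymethyl 2-({[2,4-bis(methoxymethoxy)-3,6-dimethylbenzoyl]oxy}methyl)-4,6-bis(methoxymethoxy)-5-methylbenzoate, via aryllithium 11 (not isolated)
Conditions: 2 (1.4 equiv), n-BuLi (1.3 equiv), TMEDA, THF, 0 °C; then 10 (1.0 equiv) in THF, −78 → −20 °C; aq. NH4Cl
Reagents that add atoms: none
Why: Directed ortho-metalation: n-BuLi/TMEDA coordinates to an OMOM oxygen of 2 and removes the adjacent ring proton to give aryllithium 11, which adds to the carbamate-type carbonyl of 10, and the tetrahedral adduct expels imidazolide to give ester 12. The closest known reaction type is the acylation of aryllithium and aryl Grignard reagents by alkyl imidazole-1-carboxylates, chloroformates or dicarbonates. No ring is closed and no stereocentre is formed. Regioselectivity is secured by the mirror symmetry of 2: C4 and C6 are equivalent, each is ortho to an OMOM group, and the position between the two oxygens is blocked by methyl. Chemoselectivity for the imidazolide carbonyl over the methoxymethyl ester of 10 should follow from the much higher electrophilicity of the N-acylimidazole and from the two ortho substituents that shield that ester. A second addition is not expected, because the new ester carbonyl of 12 is flanked by OMOM and methyl.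

Step 7
Reactants: 12 methoxymethyl 2-({[2,4-bis(methoxymethoxy)-3,6-dimethylbenzoyl]oxy}methyl)-4,6-bis(methoxymethoxy)-5-methylbenzoate
Product: 13 2-{[(2,4-dihydroxy-3,6-dimethylbenzoyl)oxy]methyl}-4,6-dihydroxy-5-methylbenzoic acid (target)
Conditions: 3 M HCl in MeOH, THF co-solvent, rt → 35 °C
Reagents that add atoms: none
Why: Acid-catalysed acetal cleavage (transacetalisation to dimethoxymethane) should remove the four aryl MOM ethers and the MOM ester in one operation, while the central ester should survive because its acyl carbon is flanked by two ortho substituents and its benzylic carbon is meta to both ring B oxygens; the temperature is kept low to avoid decarboxylation of the freed 2,4-dihydroxybenzoic acid.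

Compound list
1 | 2,5-dimethylbenzene-1,3-diol | Cc1cc(O)c(C)c(O)c1 | starting material
2 | 1,3-bis(methoxymethoxy)-2,5-dimethylbenzene | Cc1cc(OCOC)c(C)c(OCOC)c1 | intermediate
3 | methyl 2,4-dihydroxy-3,6-dimethylbenzoate | COC(=O)c1c(C)cc(O)c(C)c1O | starting material
4 | methyl 2,4-bis(methoxymethoxy)-3,6-dimethylbenzoate | COC(=O)c1c(C)cc(OCOC)c(C)c1OCOC | intermediate
5 | methyl 6-(lithiomethyl)-2,4-bis(methoxymethoxy)-3-methylbenzoate | [Li]Cc1cc(OCOC)c(C)c(OCOC)c1C(=O)OC | intermediate
6 | methyl 6-[(lithiooxy)methyl]-2,4-bis(methoxymethoxy)-3-methylbenzoate | [Li]OCc1cc(OCOC)c(C)c(OCOC)c1C(=O)OC | intermediate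
7 | 5,7-bis(methoxymethoxy)-6-methyl-2-benzofuran-1(3H)-one | O=C1OCc2cc(OCOC)c(C)c(OCOC)c21 | intermediate
8 | potassium 2-(hydroxymethyl)-4,6-bis(methoxymethoxy)-5-methylbenzoate | [K+].[O-]C(=O)c1c(CO)cc(OCOC)c(C)c1OCOC | intermediate
9 | methoxymethyl 2-(hydroxymethyl)-4,6-bis(methoxymethoxy)-5-methylbenzoate | COCOC(=O)c1c(CO)cc(OCOC)c(C)c1OCOC | intermediate
10 | methoxymethyl 2-{[(1H-imidazole-1-carbonyl)oxy]methyl}-4,6-bis(methoxymethoxy)-5-methylbenzoate | COCOC(=O)c1c(COC(=O)n2ccnc2)cc(OCOC)c(C)c1OCOC | intermediate
11 | [2,4-bis(methoxymethoxy)-3,6-dimethylphenyl]lithium | [Li]c1c(C)cc(OCOC)c(C)c1OCOC | intermediate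
12 | methoxymethyl 2-({[2,4-bis(methoxymethoxy)-3,6-dimethylbenzoyl]oxy}methyl)-4,6-bis(methoxymethoxy)-5-methylbenzoate | COCOC(=O)c1c(COC(=O)c2c(C)cc(OCOC)c(C)c2OCOC)cc(OCOC)c(C)c1OCOC | intermediate
13 | 2-{[(2,4-dihydroxy-3,6-dimethylbenzoyl)oxy]methyl}-4,6-dihydroxy-5-methylbenzoic acid | Cc1cc(O)c(C)c(O)c1C(=O)OCc1cc(O)c(C)c(O)c1C(=O)O | target

Total step count: 7. Longest linear sequence: 6 steps (3 → 4 → 7 → 9 → 10 → 12 → 13; steps 2 to 7).

Steps most likely to fail

Step 3. The benzylic dienolate may be oxidised by single-electron transfer and dimerise, or the alkoxide may be captured by the sulfonylimine by-product before it lactonises. The fallback sets out from 4 and comes back at 7. It replaces direct oxygen transfer by C–B bond formation and a later oxidative 1,2-migration. Anion 5 is generated as before and trapped with 2-isopropoxy-4,4,5,5-tetramethyl-1,3,2-dioxaborolane to give the isolable benzylic boronate methyl 2,4-bis(methoxymethoxy)-3-methyl-6-[(4,4,5,5-tetramethyl-1,3,2-dioxaborolan-2-yl)methyl]benzoate F1. Oxidation with NaBO3·4H2O in THF/H2O should give methyl 2-(hydroxymethyl)-4,6-bis(methoxymethoxy)-5-methylbenzoate F2, which should close to 7 under the basic conditions or on brief treatment with K2CO3 in MeOH.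

Step 4. The free benzylic hydroxyl may attack the activated acetal ester and relactonise to 7 during work-up, or under the imidazole released in step 5. The fallback sets out from 7 (through salt 8) and comes back at 13. It changes the carboxyl protection to an ester with a poorer leaving group and an orthogonal, neutral unmasking. Salt 8 is alkylated with allyl bromide in DMF to give prop-2-en-1-yl 2-(hydroxymethyl)-4,6-bis(methoxymethoxy)-5-methylbenzoate F3. CDI converts it into prop-2-en-1-yl 2-{[(1H-imidazole-1-carbonyl)oxy]methyl}-4,6-bis(methoxymethoxy)-5-methylbenzoate F4. Acylation of aryllithium 11 as in step 6 should give prop-2-en-1-yl 2-({[2,4-bis(methoxymethoxy)-3,6-dimethylbenzoyl]oxy}methyl)-4,6-bis(methoxymethoxy)-5-methylbenzoate F5. Methanolic HCl removes the four MOM ethers to give prop-2-en-1-yl 2-{[(2,4-dihydroxy-3,6-dimethylbenzoyl)oxy]methyl}-4,6-dihydroxy-5-methylbenzoate F6, in which the carboxyl group is still esterified and cannot decarboxylate. Pd(PPh3)4 with morpholine in THF at rt then frees the acid 13.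

Step 6. Lateral deprotonation of the C2 methyl group, which is flanked by both OMOM groups, may compete with ring deprotonation next to the C5 methyl, or ring metalation may stay incomplete, so that the nucleophile forms as a mixture. The fallback sets out from 2 and comes back at 11. It replaces deprotonation by regiodefined halogen–metal exchange. Bromination of 2 with NBS (1.0 equiv) in MeCN at 0 °C can only occur at the two equivalent free ring positions and should give 1-bromo-2,4-bis(methoxymethoxy)-3,6-dimethylbenzene F7. Bromine–lithium exchange with n-BuLi in THF at −78 °C then gives 11, which is acylated by 10 as in step 6.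

Further compounds
F1 | step 3 | methyl 2,4-bis(methoxymethoxy)-3-methyl-6-[(4,4,5,5-tetramethyl-1,3,2-dioxaborolan-2-yl)methyl]benzoate | COC(=O)c1c(CB2OC(C)(C)C(C)(C)O2)cc(OCOC)c(C)c1OCOC
F2 | step 3 | methyl 2-(hydroxymethyl)-4,6-bis(methoxymethoxy)-5-methylbenzoate | COC(=O)c1c(CO)cc(OCOC)c(C)c1OCOC
F3 | step 4 | prop-2-en-1-yl 2-(hydroxymethyl)-4,6-bis(methoxymethoxy)-5-methylbenzoate | C=CCOC(=O)c1c(CO)cc(OCOC)c(C)c1OCOC
F4 | step 4 | prop-2-en-1-yl 2-{[(1H-imidazole-1-carbonyl)oxy]methyl}-4,6-bis(methoxymethoxy)-5-methylbenzoate | C=CCOC(=O)c1c(COC(=O)n2ccnc2)cc(OCOC)c(C)c1OCOC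
F5 | step 4 | prop-2-en-1-yl 2-({[2,4-bis(methoxymethoxy)-3,6-dimethylbenzoyl]oxy}methyl)-4,6-bis(methoxymethoxy)-5-methylbenzoate | C=CCOC(=O)c1c(COC(=O)c2c(C)cc(OCOC)c(C)c2OCOC)cc(OCOC)c(C)c1OCOC
F6 | step 4 | prop-2-en-1-yl 2-{[(2,4-dihydroxy-3,6-dimethylbenzoyl)oxy]methyl}-4,6-dihydroxy-5-methylbenzoate | C=CCOC(=O)c1c(COC(=O)c2c(C)cc(O)c(C)c2O)cc(O)c(C)c1O
F7 | step 6 | 1-bromo-2,4-bis(methoxymethoxy)-3,6-dimethylbenzene | Brc1c(C)cc(OCOC)c(C)c1OCOC
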